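**Strategy.** Ring A is cut at C3–C4 and C5–C10 into tiglic aldehyde and a 2E,4E-diene whose C9–C8–C7 arm is a ketal-masked methyl ketone and whose other terminus bears a dimethylphenylsilyl group. One catalytic enantioselective Diels–Alder reaction closes ring A and sets C3, C4, C5 and C10: the cis C14/C15 methyls on C5/C4 copy the E-enal geometry, the formyl-endo mode places C6 cis to C9 (the later cis C5–C10 fusion), and the silyl group lands 3α, trans to C15, as a latent hydroxyl. Aldol closure of ring B (C6–C7), C9 oxygenation, C7 isopropenylation and a late esterification complete the route.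

Key step: step 5

Remark (numbering): eremophilane numbering is used throughout (ring A = C1–C5 and C10; ring B = C5–C10; C14 on C5, C15 on C4; β = the face of C14/C15).

Remark (assumptions): the silyl group on the free diene terminus takes no part in bond formation and is carried as a masked 3α-hydroxyl, because a later allylic oxidation and ketone reduction at C3 would be uncertain in regio- and stereochemistry. The catalyst antipode is assigned from the formyl C–H···O binding model; should the sense prove opposite, the S-catalyst would be used.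

**Route**

Step 1
Reactants: 1 ethyl 2-(2-methyl-1,3-dioxolan-2-yl)acetate
Product: 2 2-(2-methyl-1,3-dioxolan-2-yl)acetaldehyde
Conditions: i-Bu2AlH (1.05 equiv), CH2Cl2, −78 °C; aq. potassium sodium tartrate work-up
Reagents that add atoms: none
Why: Partial ester reduction should stop at the aldehyde because the aluminium hemiacetal persists at −78 °C, and the ketal is inert to hydride.

Step 2
Reactants: 2 2-(2-methyl-1,3-dioxolan-2-yl)acetaldehyde; 3 triiodomethane
Product: 4 2-[(2E)-3-iodoprop-2-en-1-yl]-2-methyl-1,3-dioxolane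
Conditions: CrCl2 (6 equiv), THF/dioxane, 0 °C → rt
Reagents that add atoms: none
Why: Takai olefination (gem-dichromium addition, anti elimination) should give the E-iodoalkene under neutral conditions that spare the ketal and the enolisable β-ketal aldehyde.

Step 3
Reactants: 5 ethynyl(dimethyl)phenylsilane
Product: 6 dimethyl(phenyl)[(E)-2-(4,4,5,5-tetramethyl-1,3,2-dioxaborolan-2-yl)ethenyl]silane
Conditions: pinacolborane (1.1 equiv), Cp2Zr(H)Cl (5 mol%), Et3N (10 mol%), neat, 60 °C
Reagents that add atoms: pinacolborane, [H]B1OC(C)(C)C(C)(C)O1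
Why: Zirconocene-catalysed syn hydroboration of the terminal alkyne places boron on the unsubstituted carbon and so fixes the E geometry.

Step 4
Reactants: 4 2-[(2E)-3-iodoprop-2-en-1-yl]-2-methyl-1,3-dioxolane; 6 dimethyl(phenyl)[(E)-2-(pinacolboryl)ethenyl]silane
Product: 7 2-[(2E,4E)-5-[dimethyl(phenyl)silyl]penta-2,4-dien-1-yl]-2-methyl-1,3-dioxolane
Conditions: Pd(PPh3)4 (5 mol%), K3PO4 (3 equiv), THF/H2O, 50 °C
Reagents that add atoms: none
Why: Suzuki–Miyaura coupling of an alkenyl iodide with an alkenyl boronate proceeds with retention at both alkenes, so the 2E,4E-diene should result, with vinylsilane and ketal untouched.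

Step 5
Reactants: 7 2-[(2E,4E)-5-[dimethyl(phenyl)silyl]penta-2,4-dien-1-yl]-2-methyl-1,3-dioxolane; 8 (E)-2-methylbut-2-enal
Product: 9 (1S,2S,5R,6R)-5-[dimethyl(phenyl)silyl]-1,6-dimethyl-2-[(2-methyl-1,3-dioxolan-2-yl)methyl]cyclohex-3-ene-1-carbaldehyde
Conditions: (R)-B-(o-tolyl)oxazaborolidine derived from (R)-α,α-diphenylprolinol (20 mol%), Tf2NH (18 mol%), enal in excess (3 equiv), CH2Cl2 (concentrated), −78 → −20 °C
Reagents that add atoms: none
Why: The N-protonated oxazaborolidine binds the formyl oxygen of the s-trans enal (formyl C–H···O contact to the ring oxygen) and lowers its LUMO, so a concerted but asynchronous, suprafacial intermolecular [4+2] cycloaddition closes the six-membered ring A by forming C3–C4 and C5–C10; the closest known reaction type is the cationic oxazaborolidine-catalysed Diels–Alder reaction of α-substituted enals with open-chain 1-substituted dienes. Regiochemistry: the enal β-carbon (C4) should bond to the silyl-bearing terminus, which is favoured by the alkyl donor on the other terminus and by β-silyl stabilisation of the developing charge, so the alkyl-bearing terminus bonds to the quaternary α-carbon (C5). C4 and C5: the cis C14/C15 methyls are the retained E geometry of the enal. C10 and C3: both diene termini are E, so the C9 chain and the silyl group emerge cis to each other, and the formyl-endo transition state places both cis to the formyl carbon C6, giving the future cis ring fusion and the 3α (trans to C15) latent hydroxyl. Absolute configuration: the convex-face phenyl of the catalyst screens one enal face, and the R-catalyst should leave the Cα si face open to C10. The step needs bonding of C5 to the alkyl-bearing terminus, endo orientation and facial control, which are secured by the 1,4-substitution pattern of the diene, the endo preference of the Lewis-acid-bound formyl group and the catalyst, respectively.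

Step 6
Reactants: 9 the cycloadduct
Product: 10 (1S,2R,3R,6R)-3-[dimethyl(phenyl)silyl]-1,2-dimethyl-6-[(2-methyl-1,3-dioxolan-2-yl)methyl]cyclohexane-1-carbaldehyde
Conditions: H2 (1 atm), PtO2 (5 mol%), EtOAc, rt
Reagents that add atoms: none
Why: Heterogeneous hydrogenation of the only C=C bond (C1=C2) creates no stereocentre; platinum is chosen over palladium to suppress migration of the double bond towards C10 or silyl-bearing C3, and the hindered aldehyde, arylsilane and ketal should survive at one atmosphere.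

Step 7
Reactants: 10 the saturated ketal aldehyde
Product: 13 cis-fused enone 3α-[dimethyl(phenyl)silyl]-4β,5β-dimethyl-10βH-decal-6-en-8-one [(4aR,5R,6R,8aR)-6-[dimethyl(phenyl)silyl]-4a,5-dimethyl-4a,5,6,7,8,8a-hexahydronaphthalen-2(1H)-one], via keto aldehyde 11 (not isolated), via β-hydroxy ketone 12 (not isolated)
Conditions: 1 M HCl, THF, rt; then KOH, MeOH, 0 °C → rt
Reagents that add atoms: water, O
Why: Ketal hydrolysis unmasks the C8 methyl ketone, whose C7 enolate adds to the non-enolisable C6 aldehyde (intramolecular aldol) and E1cB dehydration closes ring B at C6–C7; the fusion stays cis because C6 and C9 were set cis in step 5 and neither C5 nor C10 is enolisable.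

Step 8
Reactants: 13 the enone
Product: 14 8-(tert-butyldimethylsilyloxy)-3α-[dimethyl(phenyl)silyl]-4β,5β-dimethyl-10βH-decal-6,8-diene
Conditions: TBSOTf (1.3 equiv), Et3N (2 equiv), CH2Cl2, 0 °C
Reagents that add atoms: tert-butyldimethylsilyl trifluoromethanesulfonate, CC(C)(C)[Si](C)(C)OS(=O)(=O)C(F)(F)F
Why: Soft enolisation of the enone can only occur towards C9, since quaternary C5 offers no γ-hydrogen, and should give the cross-conjugated 2-silyloxy diene.

Step 9
Reactants: 14 the silyloxy diene
Product: 16 9β-(tert-butyldimethylsilyloxy)-3α-[dimethyl(phenyl)silyl]-4β,5β-dimethyl-10βH-decal-6-en-8-one, via silyloxy epoxide 15 (not isolated)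
Conditions: dimethyldioxirane, acetone, −78 → 0 °C; then rt
Reagents that add atoms: dimethyldioxirane, CC1(C)OO1
Why: Rubottom oxidation: the electron-rich C8=C9 enol ether is epoxidised from the convex β-face (C1 and C4 of ring A occupy the α-face of ring B) and 1,4-silyl migration in the epoxide delivers the 9β-silyloxy ketone, so C9 is set by steric approach control and is also the equatorial, thermodynamically preferred epimer.

Step 10
Reactants: 16 the silyl-protected ketol
Product: 17 9β-(tert-butyldimethylsilyloxy)-3α-hydroxy-4β,5β-dimethyl-10βH-decal-6-en-8-one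
Conditions: Hg(OAc)2 (1.5 equiv), AcOOH (32% in AcOH), AcOH, rt
Reagents that add atoms: peracetic acid, CC(=O)OO
Why: Tamao–Fleming oxidation: mercuridesilylation removes the phenyl group from silicon and the peracid-induced 1,2-shift of C3 from silicon to oxygen occurs with retention, so the 3α-silyl group of step 5 should become the 3α-hydroxyl while the electron-poor enone is left alone.

Step 11
Reactants: 17 the hydroxy enone
Product: 18 9β-(tert-butyldimethylsilyloxy)-3α-hydroxy-7-iodo-4β,5β-dimethyl-10βH-decal-6-en-8-one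
Conditions: I2 (2.5 equiv), pyridine/CH2Cl2 (1:1), 0 °C → rt
Reagents that add atoms: iodine, II
Why: Enone α-iodination (pyridine conjugate addition, iodination of the enolate, elimination) should put iodine on C7, the only enone α-position.

Step 12
Reactants: 18 the iodo enone; 19 4,4,5,5-tetramethyl-2-(prop-1-en-2-yl)-1,3,2-dioxaborolane
Product: 20 9β-(tert-butyldimethylsilyloxy)-3α-hydroxy-4β,5β-dimethyl-7-(prop-1-en-2-yl)-10βH-decal-6-en-8-one
Conditions: Pd(dppf)Cl2 (5 mol%), K3PO4 (3 equiv), dioxane/H2O, 50 °C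
Reagents that add atoms: none
Why: Suzuki–Miyaura coupling of a 2-iodoenone with an alkenyl boronate forms C7–C11; the free hydroxyl and silyl ether are tolerated.

Step 13
Reactants: 20 the cross-conjugated dienone
Product: 22 (3R,4R,5R,7R,9R,10S)-9-(tert-butyldimethylsilyloxy)-3-hydroxyeremophil-11-en-8-one, via copper enolate 21 (not isolated)
Conditions: [(Ph3P)CuH]6 (0.5 equiv), H2O (5 equiv), THF, rt; aq. NH4Cl; then DBU (0.2 equiv), CH2Cl2, 0 °C, short contact
Reagents that add atoms: none
Why: Conjugate hydride delivery to C6 gives the enolate, which is protonated at C7 (α-protonation of the dienolate keeps the isopropenyl double bond out of conjugation), and brief amidine equilibration should converge on the 7β epimer, whose isopropenyl group is equatorial and avoids the syn-axial C4.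

Step 14
Reactants: 23 (R)-2-ethyloxirane; 24 trimethylsulfonium iodide
Product: 26 (R)-pent-1-en-3-ol, via sulfonium alkoxide 25 (not isolated)
Conditions: Me3S+ I− (3 equiv), n-BuLi (3 equiv), THF, −10 °C → rt
Reagents that add atoms: none
Why: One-carbon homologation of an epoxide with excess dimethylsulfonium methylide: opening at the terminal carbon gives the betaine, which loses dimethyl sulfide to the allylic alcohol without touching the stereocentre.

Step 15
Reactants: 26 (R)-pent-1-en-3-ol; 27 (Z)-2-methylbut-2-enoic acid (angelic acid)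
Product: 29 (R)-pent-1-en-3-yl (Z)-2-methylbut-2-enoate, via mixed anhydride 28 (not isolated)
Conditions: 2,4,6-Cl3C6H2COCl, Et3N, toluene, rt; then the alcohol, toluene, 70 °C
Reagents that add atoms: none
Why: Yamaguchi-type acylation through the mixed anhydride, attacked at the less hindered angeloyl carbonyl; leaving out a nucleophilic catalyst should avoid Z → E isomerisation to the tiglate.

Step 16
Reactants: 29 the angelate; 30 acrylic acid
Product: 31 (2E,4R)-4-{[(2Z)-2-methylbut-2-enoyl]oxy}hex-2-enoic acid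
Conditions: acrylic acid (4 equiv), second-generation Hoveyda–Grubbs catalyst (5 mol%), CH2Cl2, 40 °C
Reagents that add atoms: none
Why: Olefin cross-metathesis of the monosubstituted alkene with acrylic acid should give the E-enoic acid, the trisubstituted electron-poor angelate alkene being inert to the ruthenium carbene.

Step 17
Reactants: 31 the side-chain acid; 22 the hydroxy ketone
Product: 33 (3R,4R,5R,7R,9R,10S)-9-(tert-butyldimethylsilyloxy)-8-oxoeremophil-11-en-3-yl (2E,4R)-4-{[(2Z)-2-methylbut-2-enoyl]oxy}hex-2-enoate, via mixed anhydride 32 (not isolated)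
Conditions: 2,4,6-Cl3C6H2COCl, Et3N, THF, 0 °C; then the hydroxy ketone, DMAP (0.3 equiv), toluene, rt
Reagents that add atoms: none
Why: Yamaguchi esterification of the equatorial 3α-hydroxyl, the only free hydroxyl since the C9 oxygen is silylated; no stereocentre is involved.

Step 18
Reactants: 33 the silyl-protected ester
Product: 34 (3R,4R,5R,7R,9R,10S)-9-hydroxy-8-oxoeremophil-11-en-3-yl (2E,4R)-4-{[(2Z)-2-methylbut-2-enoyl]oxy}hex-2-enoate
Conditions: HF·pyridine, pyridine, THF, 0 °C → rt
Reagents that add atoms: none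
Why: Buffered fluoride cleavage of the secondary silyl ether is only weakly acidic, so C7, the isopropenyl position and the Z-angelate should be unaffected.

**Compound list**

1 | ethyl 2-(2-methyl-1,3-dioxolan-2-yl)acetate (commercial ethylene ketal of ethyl acetoacetate) | CCOC(=O)CC1(C)OCCO1 | starting material
2 | 2-(2-methyl-1,3-dioxolan-2-yl)acetaldehyde | O=CCC1(C)OCCO1 | intermediate
3 | triiodomethane | IC(I)I | starting material
4 | 2-[(2E)-3-iodoprop-2-en-1-yl]-2-methyl-1,3-dioxolane | I/C=C/CC1(C)OCCO1 | intermediate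
5 | ethynyl(dimethyl)phenylsilane | C#C[Si](C)(C)c1ccccc1 | starting material
6 | dimethyl(phenyl)[(E)-2-(4,4,5,5-tetramethyl-1,3,2-dioxaborolan-2-yl)ethenyl]silane | C[Si](C)(c1ccccc1)/C=C/B1OC(C)(C)C(C)(C)O1 | intermediate
7 | 2-[(2E,4E)-5-[dimethyl(phenyl)silyl]penta-2,4-dien-1-yl]-2-methyl-1,3-dioxolane | C[Si](C)(c1ccccc1)/C=C/C=C/CC1(C)OCCO1 | intermediate
8 | (E)-2-methylbut-2-enal (tiglic aldehyde) | C/C=C(\C)C=O | starting material
9 | (1S,2S,5R,6R)-5-[dimethyl(phenyl)silyl]-1,6-dimethyl-2-[(2-methyl-1,3-dioxolan-2-yl)methyl]cyclohex-3-ene-1-carbaldehyde (formyl, silyl and side chain all cis; both methyls on the other face) | O=C[C@@]1(C)[C@H](C=C[C@@H]([Si](C)(C)c2ccccc2)[C@@H]1C)CC3(C)OCCO3 | intermediate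
10 | (1S,2R,3R,6R)-3-[dimethyl(phenyl)silyl]-1,2-dimethyl-6-[(2-methyl-1,3-dioxolan-2-yl)methyl]cyclohexane-1-carbaldehyde | O=C[C@@]1(C)[C@H](CC[C@@H]([Si](C)(C)c2ccccc2)[C@@H]1C)CC3(C)OCCO3 | intermediate
11 | (1S,2R,3R,6R)-3-[dimethyl(phenyl)silyl]-1,2-dimethyl-6-(2-oxopropyl)cyclohexane-1-carbaldehyde | O=C[C@@]1(C)[C@H](CC[C@@H]([Si](C)(C)c2ccccc2)[C@@H]1C)CC(C)=O | intermediate (not isolated)
12 | 3α-[dimethyl(phenyl)silyl]-6-hydroxy-4β,5β-dimethyl-10βH-decalin-8-one (C6 carbinol configuration undefined) | O=C1CC(O)[C@@]2(C)[C@H](CC[C@@H]([Si](C)(C)c3ccccc3)[C@@H]2C)C1 | intermediate (not isolated)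
13 | 3α-[dimethyl(phenyl)silyl]-4β,5β-dimethyl-10βH-decal-6-en-8-one | O=C1C=C[C@@]2(C)[C@H](CC[C@@H]([Si](C)(C)c3ccccc3)[C@@H]2C)C1 | intermediate
14 | 8-(tert-butyldimethylsilyloxy)-3α-[dimethyl(phenyl)silyl]-4β,5β-dimethyl-10βH-decal-6,8-diene | CC(C)(C)[Si](C)(C)OC1C=C[C@@]2(C)[C@H](CC[C@@H]([Si](C)(C)c3ccccc3)[C@@H]2C)C=1 | intermediate
15 | 8,9β-epoxy-8-(tert-butyldimethylsilyloxy)-3α-[dimethyl(phenyl)silyl]-4β,5β-dimethyl-10βH-decal-6-ene | CC(C)(C)[Si](C)(C)O[C@]13C=C[C@@]2(C)[C@H](CC[C@@H]([Si](C)(C)c4ccccc4)[C@@H]2C)[C@H]1O3 | intermediate (not isolated)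
16 | 9β-(tert-butyldimethylsilyloxy)-3α-[dimethyl(phenyl)silyl]-4β,5β-dimethyl-10βH-decal-6-en-8-one | O=C1C=C[C@@]2(C)[C@H](CC[C@@H]([Si](C)(C)c3ccccc3)[C@@H]2C)[C@H]1O[Si](C)(C)C(C)(C)C | intermediate
17 | 9β-(tert-butyldimethylsilyloxy)-3α-hydroxy-4β,5β-dimethyl-10βH-decal-6-en-8-one | O=C1C=C[C@@]2(C)[C@H](CC[C@@H](O)[C@@H]2C)[C@H]1O[Si](C)(C)C(C)(C)C | intermediate
18 | 9β-(tert-butyldimethylsilyloxy)-3α-hydroxy-7-iodo-4β,5β-dimethyl-10βH-decal-6-en-8-one | O=C1C(I)=C[C@@]2(C)[C@H](CC[C@@H](O)[C@@H]2C)[C@H]1O[Si](C)(C)C(C)(C)C | intermediate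
19 | 4,4,5,5-tetramethyl-2-(prop-1-en-2-yl)-1,3,2-dioxaborolane | CC(=C)B1OC(C)(C)C(C)(C)O1 | starting material
20 | 9β-(tert-butyldimethylsilyloxy)-3α-hydroxy-4β,5β-dimethyl-7-(prop-1-en-2-yl)-10βH-decal-6-en-8-one | O=C1C(C(C)=C)=C[C@@]2(C)[C@H](CC[C@@H](O)[C@@H]2C)[C@H]1O[Si](C)(C)C(C)(C)C | intermediate
21 | monovalent-copper 7(8)-enolate of 22 (phosphine ligand omitted) | [Cu]OC1=C(C(C)=C)C[C@@]2(C)[C@H](CC[C@@H](O)[C@@H]2C)[C@H]1O[Si](C)(C)C(C)(C)C | intermediate (not isolated)
22 | (3R,4R,5R,7R,9R,10S)-9-(tert-butyldimethylsilyloxy)-3-hydroxyeremophil-11-en-8-one (3α-OH, 7β-isopropenyl, 9β-OTBS, 10β-H) | O=C1[C@@H](C(C)=C)C[C@@]2(C)[C@H](CC[C@@H](O)[C@@H]2C)[C@H]1O[Si](C)(C)C(C)(C)C | intermediate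
23 | (R)-2-ethyloxirane | CC[C@@H]1CO1 | starting material
24 | trimethylsulfonium iodide | C[S+](C)C.[I-] | starting material
25 | (R)-[3-oxidopentyl]dimethylsulfonium (betaine) | CC[C@@H]([O-])CC[S+](C)C | intermediate (not isolated)
26 | (R)-pent-1-en-3-ol | C=C[C@H](O)CC | intermediate
27 | (Z)-2-methylbut-2-enoic acid (angelic acid) | OC(=O)/C(C)=C\C | starting material
28 | (Z)-2-methylbut-2-enoic 2,4,6-trichlorobenzoic anhydride | O=C(OC(=O)/C(C)=C\C)c1c(Cl)cc(Cl)cc1Cl | intermediate (not isolated)
29 | (R)-pent-1-en-3-yl (Z)-2-methylbut-2-enoate | C=C[C@H](OC(=O)/C(C)=C\C)CC | intermediate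
30 | acrylic acid | C=CC(=O)O | starting material
31 | (2E,4R)-4-{[(2Z)-2-methylbut-2-enoyl]oxy}hex-2-enoic acid | OC(=O)/C=C/[C@@H](CC)OC(=O)/C(C)=C\C | intermediate
32 | mixed anhydride of 31 with 2,4,6-trichlorobenzoic acid | O=C(OC(=O)/C=C/[C@@H](CC)OC(=O)/C(C)=C\C)c1c(Cl)cc(Cl)cc1Cl | intermediate (not isolated)
33 | (3R,4R,5R,7R,9R,10S)-9-(tert-butyldimethylsilyloxy)-8-oxoeremophil-11-en-3-yl (2E,4R)-4-{[(2Z)-2-methylbut-2-enoyl]oxy}hex-2-enoate | O=C1[C@@H](C(C)=C)C[C@@]2(C)[C@H](CC[C@@H](OC(=O)/C=C/[C@@H](CC)OC(=O)/C(C)=C\C)[C@@H]2C)[C@H]1O[Si](C)(C)C(C)(C)C | intermediate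
34 | (3R,4R,5R,7R,9R,10S)-9-hydroxy-8-oxoeremophil-11-en-3-yl (2E,4R)-4-{[(2Z)-2-methylbut-2-enoyl]oxy}hex-2-enoate (3α-acyloxy, 4β,5β-dimethyl, 7β-isopropenyl, 9β-OH, 10β-H) | C=C(C)[C@H]1C[C@@]2(C)[C@H](CC[C@@H](OC(=O)/C=C/[C@@H](CC)OC(=O)/C(C)=C\C)[C@@H]2C)[C@@H](O)C1=O | target

**Step count and risk**

Total: 18 steps. Longest linear sequence: 14 steps (1, 2, 4–13, 17, 18).

Steps most likely to fail:

Step 5. The cycloaddition may stall because the β-methyl of the enal meets the silyl-bearing diene terminus in the leading bond. The ketal may also sequester the boron catalyst, the first-formed bond may collapse by loss of silicon instead of ring closure, or facial control may be eroded. Fallback: from 7 and 8 the cycloaddition is driven with an achiral aluminium Lewis acid (Me2AlCl, CH2Cl2, −78 → −30 °C), which should give 9 as a racemate, that is together with its mirror image F1. Condensation of the mixture with (1R,2R)-N,N'-dimethyl-1,2-diphenylethane-1,2-diamine (MgSO4, CH2Cl2) should give the two diastereomeric imidazolidines, aminal F2 from 9 and aminal F3 from F1, which are separated by chromatography. Mild hydrolysis of F2 (wet silica gel or dilute aqueous oxalic acid) releases 9, where the route is rejoined.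

Step 10. The peracid may attack the α-silyloxy enone (Baeyer–Villiger-type insertion or loss of the silyl ether in acetic acid) faster than the hindered secondary C–Si bond is oxidised. Fallback: from 13 the same mercury-assisted peracid oxidation is run before C9 is oxygenated, giving hydroxy enone F4. TESCl/imidazole in DMF then gives triethylsilyl ether F5. TBSOTf/Et3N and dimethyldioxirane, as in steps 8 and 9, give dienol ether F6 and, through silyloxy epoxide F7, bis-silyl ether F8. PPTS in MeOH at 0 °C cleaves only the triethylsilyl ether and returns the route to 17.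

Step 13. Hydride may add to the carbonyl of the hindered dienone, or the isopropenyl double bond may migrate into conjugation while C7 is being equilibrated. Fallback: from 17 the enone double bond is hydrogenated (H2, Pd/C, EtOAc) to saturated ketone F9. Its lithium enolate on the C7 methylene side (LiN(SiMe3)2, 2.2 equiv, THF) then undergoes palladium-catalysed α-alkenylation with 2-bromopropene (Pd2(dba)3, P(t-Bu)3), followed by a cold buffered quench. This should give 22 directly, where the route is rejoined, without ever forming the dienone.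

**Further compounds**

F1 | step 5 | (1R,2R,5S,6S)-5-[dimethyl(phenyl)silyl]-1,6-dimethyl-2-[(2-methyl-1,3-dioxolan-2-yl)methyl]cyclohex-3-ene-1-carbaldehyde (mirror image of 9) | O=C[C@]1(C)[C@@H](C=C[C@H]([Si](C)(C)c2ccccc2)[C@H]1C)CC3(C)OCCO3
F2 | step 5 | (4R,5R)-1,3-dimethyl-4,5-diphenylimidazolidine aminal of 9 | CN1[C@H](c2ccccc2)[C@H](N(C)C1[C@@]3(C)[C@H](C=C[C@@H]([Si](C)(C)c4ccccc4)[C@@H]3C)CC5(C)OCCO5)c1ccccc1
F3 | step 5 | (4R,5R)-1,3-dimethyl-4,5-diphenylimidazolidine aminal of F1 | CN1[C@H](c2ccccc2)[C@H](N(C)C1[C@]3(C)[C@@H](C=C[C@H]([Si](C)(C)c4ccccc4)[C@H]3C)CC5(C)OCCO5)c1ccccc1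
F4 | step 10 | 3α-hydroxy-4β,5β-dimethyl-10βH-decal-6-en-8-one | O=C1C=C[C@@]2(C)[C@H](CC[C@@H](O)[C@@H]2C)C1
F5 | step 10 | 4β,5β-dimethyl-3α-(triethylsilyloxy)-10βH-decal-6-en-8-one | O=C1C=C[C@@]2(C)[C@H](CC[C@@H](O[Si](CC)(CC)CC)[C@@H]2C)C1
F6 | step 10 | 8-(tert-butyldimethylsilyloxy)-4β,5β-dimethyl-3α-(triethylsilyloxy)-10βH-decal-6,8-diene | CC(C)(C)[Si](C)(C)OC1C=C[C@@]2(C)[C@H](CC[C@@H](O[Si](CC)(CC)CC)[C@@H]2C)C=1
F7 | step 10 | 8,9β-epoxy-8-(tert-butyldimethylsilyloxy)-4β,5β-dimethyl-3α-(triethylsilyloxy)-10βH-decal-6-ene | CC(C)(C)[Si](C)(C)O[C@]13C=C[C@@]2(C)[C@H](CC[C@@H](O[Si](CC)(CC)CC)[C@@H]2C)[C@H]1O3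
F8 | step 10 | 9β-(tert-butyldimethylsilyloxy)-4β,5β-dimethyl-3α-(triethylsilyloxy)-10βH-decal-6-en-8-one | O=C1C=C[C@@]2(C)[C@H](CC[C@@H](O[Si](CC)(CC)CC)[C@@H]2C)[C@H]1O[Si](C)(C)C(C)(C)C
F9 | step 13 | 9β-(tert-butyldimethylsilyloxy)-3α-hydroxy-4β,5β-dimethyl-10βH-decalin-8-one | O=C1CC[C@@]2(C)[C@H](CC[C@@H](O)[C@@H]2C)[C@H]1O[Si](C)(C)C(C)(C)C
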